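Winter has a ratio of 1.30, and that is its J ratio, the J charged over the Q charged. Maple, the nearest earlier run, has 1.65. I assume that each L takes one Q and one J, so control of the ceiling changes hands where this ratio crosses one. Above the crossing Q is the limiting reagent by the charge, so the ceiling on L is the whole Q charged. Below it J is, and the ratio itself, as a percentage, caps L.

| flask | Q | J | temperature | remark | time |
|---|---|---|---|---|---|
| elm | 0.32 M | 1.04 M | 50 °C | run made earlier |  |
| maple | 0.63 M | 1.04 M | 72 °C | run made earlier |  |
| winter | 0.80 M | 1.04 M | 80 °C |  | 12 d |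
| autumn | 0.52 M | 1.04 M | 40 °C |  | 12 d |

| elm: time / d | elm: L / % | maple: time / h | maple: L / % |
|---|---|---|---|
| 1.25 | 25.8 | 3.00 | 38.2 |
| 2.50 | 38.4 | 8.00 | 56.9 |
| 4.00 | 42.6 | 20.0 | 59.4 |
| 5.00 | 42.2 | 40.0 | 59.9 |

(each reading ± 1 percentage point)

1. which one finishes higher in amount of L, in percent of the Q charged ("neither" within 2 percentage points) (winter / autumn / neither)
2. amount of L at the end, in percent of the Q charged, winter
3. amount of L at the end, in percent of the Q charged, autumn



Maple stands above the crossing, yet its last reading is 59.9%, so something other than the charge stops it. Elm has the higher J ratio, 3.25, but it gives less L, 42.6% at 4.00 d. It is also the cooler run, at 50 °C against 72 °C. The two runs differ in both settings, so I cannot part the ratio from the temperature, and I read no more than that the warmer run gave more L.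

Winter, with 1.30, is on maple's side of the crossing and warmer, at 80 °C, so I expect it above maple's 59.9%. Autumn, with 2.00, is on the same side but cooler than elm, at 40 °C, so I expect it below elm's 42.6%. My choice is winter.

The forecast gives winter as higher, with 62.5% against 29.5%, starting from this: “The plateaus in both runs are flat, which suggests an equilibrium”.

The flask gives 61.9% for winter and 26.2% for autumn, so winter finishes higher.

    L ⇌ E (K = 1.70, k = 0.0434 h⁻¹, Ea = 94.0 kJ mol⁻¹, ΔH = −52.0 kJ mol⁻¹)
    Z + G → L (k = 0.0325 M⁻¹ h⁻¹, Ea = 96.0 kJ mol⁻¹)
    J → G (k = 0.0164 h⁻¹, Ea = 103 kJ mol⁻¹)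
    Q ⇌ Z (K = 1.41, k = 0.0285 h⁻¹, Ea = 105 kJ mol⁻¹, ΔH = 32.0 kJ mol⁻¹)
    2 Z → D (k = 0.0283 M⁻¹ h⁻¹, Ea = 76.0 kJ mol⁻¹)
    (constants at 40 °C)

Winter, at its J ratio of 1.30, ends with L at 61.9%, D at 27.1% and E at 11.0%, and G stands at 0.457 M. Its answer has moved by 5 points once J is down to 0.805 M, a ratio of 1.01. The neighbour flask is winter with J cut to 0.62 M. Its J ratio is 0.775 equiv, below the crossing, so by the charge J is the limiting reagent and the ceiling on L is 77.5%. There L ends at 51.1%, under that ceiling, with E at 9.05% and D at 39.8%, while Q stands at 0% and G still stands at 0.139 M.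

The earlier runs and the new flask were computed for an exercise; the scatter is artificial.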